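(The data come from a simulation for an exercise, and the scatter is random.)

I could not let Sub go one for one into Ptn: in the winter run 1.35 M of Sub had gone by 40.0 h, more than the 1.2 M of Ptn charged. The dusk run, whose Ptn exceeded its Sub, still held 31% of its Sub at 40.0 h.

| flask | Sub | Ptn | remark | time |
|---|---|---|---|---|
| dusk | 1 M | 1.2 M | run made earlier |  |
| winter | 3 M | 1.2 M | run made earlier |  |
| beta | 1.5 M | 1.60 M |  | 5.0 d |
| alpha | 1.5 M | 1.20 M |  | 5.0 d |

| run | time / h | Sub / % | Prd / % |
|---|---|---|---|
| dusk | 8.00 | 50 | 5 |
| dusk | 15.0 | 41 | 4 |
| dusk | 20.0 | 40 | 0 |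
| dusk | 30.0 | 33 | 7 |
| dusk | 40.0 | 31 | 3 |
| winter | 3.00 | 73 | 9 |
| winter | 6.00 | 67 | 2 |
| winter | 10.0 | 60 | 2 |
| winter | 15.0 | 58 | 2 |
| winter | 25.0 | 58 | 2 |
| winter | 40.0 | 55 | 0 |

(standard deviation of a reading: 2 percentage points)

- what has gone from Sub into another species counts as reacted, even if it can come back

* part of the Sub that has reacted at the end, beta
* part of the Sub that has reacted at the end, alpha
* what raising the concentration of Ptn from its lowest to its highest value here does to the part of the Sub that has reacted (changes below 5 percentage points count as none) (it rises / it falls / no change)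

So I stopped counting moles and compared stopping levels. Let E be the stoichiometric ratio, Ptn charged over Sub charged: 0.400 in winter, 1.20 in dusk. The last Sub readings of the two runs gave 30.0% of the Sub charged per equivalent; this is the leverage Y, the drop in the stopping level of Sub per equivalent of Ptn charged. Drawn back to E of zero, the line stood at 67.0%. For alpha it gave 57.0% reacted, and for beta 65.0%.

I doubted the straight line, but both flasks lie between the two runs, so I was interpolating. I doubted the dusk reading too, since Sub was still sinking, from 33% to 31%. One more such step lifts Y to 32.5% and the alpha answer by 1 percentage point, less than the scatter. So I kept my numbers.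

The forecast said 80% for beta and 68% for alpha, and that with more Ptn it rises, reading “a reversible adduct”; mine stood lower.

The flask gave 68.6% for beta and 59.7% for alpha; with more Ptn it rises, by 9 points, where Y had given 8 points.

    Ptn + Byp ⇌ Ptn.Byp, settled at all times (K = 3100 M⁻¹)
    Sub + Ptn ⇌ Byp + Prd (K = 0.730, k = 0.0640 M⁻¹ h⁻¹)
    Sub ⇌ Imd (K = 0.460, k = 0.0540 h⁻¹)
    Prd ⇌ Ofp (K = 31.0, k = 0.470 h⁻¹)

In alpha, Sub and Imd relax into each other with a half-life of 0.169 d by that step alone, short against 5.0 d, while at the end the forward step from Sub + Ptn uses Sub at 0.0060 of the forward rate of the step to Imd. Ptn, the limiting reagent of alpha, has 0.42% of its charge left against 40% of Sub, with half of its charge lying as Ptn.Byp. For a neighbour of alpha charged with 3.0 M of Ptn, E lies beyond both runs, and Y, now extrapolated, gives 93.0% reacted. The computed neighbour flask gives 95.9% reacted, with 90.8% of its Sub as Ofp.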